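## Structural features

The target is a pentasubstituted phenol whose carbon Ar6 is bonded to C2 of a 1,2-dimethylbicyclo[3.1.0]hexane: a cyclopentane (C1–C5) fused along C1–C5 to a cyclopropane whose third carbon is C6. The bicycle carries three contiguous stereocentres, C1 (S), C2 (R) and C5 (R). C1 and C2 are adjacent quaternary carbons, their methyl groups are cis, and the arene lies on the same face of the five-membered ring as the cyclopropane methylene C6. Around the arene the substituents run Ar1 OH, Ar2 Br, Ar3 CH3, Ar4 Br, Ar5 H, Ar6 bicycle, so both bromines are ortho or para to oxygen and Ar2 is wedged between hydroxyl and methyl. The fragile elements are the cyclopropane and the aryl bromides: strong protic or Lewis acid can open C1–C6 with capture of C1 by the neighbouring phenol oxygen, and the bromides would not survive organometallic or hydrogenation steps. The real difficulty is the Ar6–C2 bond, which joins an ortho-oxygenated arene carbon to a quaternary carbon that has a second quaternary neighbour, together with control of C2 relative to the cyclopropane. The plan uses the 1,3-relationship of Ar1–OH and Ar3–CH3 across Ar2: Ar2, Ar1 and Ar6 map onto C2, C3 and C4 of a β-keto ester whose C4 is already bonded to C2 of the bicycle, Ar3–Ar5 map onto a masked 3-oxobutanal, and the ester carbon on Ar2 marks the place of the hindered bromine.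

## Logic of the disconnections

**22 to 20.** Both C–Br bonds are cut first: Ar4–Br goes back to Ar4–H and Ar2–Br to an Ar2–CO2H bond, with 21 lying in between. This keeps halogen out of every reductive and organometallic step and lets a carboxyl group that arrives with the ring mark the crowded ortho position. The gain is that the bromine pattern needs no separate regiocontrol. The forward step must put electrophilic bromine on the free para carbon and on the carboxyl-bearing ortho carbon, and the hydrogen bromide must be neutralised so that the cyclopropane is not opened.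

**20 to 19.** The carboxyl O–H is traced to an O–CH2Ph bond. The carbonyl is flanked by two ortho substituents, so hydrolysis at that carbon would be slow and would end with an acidification beside an acid-labile cyclopropane; a benzylic C–O bond can be cut by hydrogen away from the crowded centre and without acid. The simplification is modest but it fixes the order of events: hydrogenolysis must precede bromination, and the unactivated cyclopropane must be left untouched by the catalyst.

**19 to 15 and 16.** The benzene ring is cut at Ar5–Ar6 and Ar2–Ar3. The cut removes the whole arene and turns the hindered Ar6–C2 bond into an ordinary bond between the diene terminus of 15 and C2, so it is never made by coupling. The forward step must pair the terminal diene carbon with the acetal carbon of 16 and the central diene carbon with its ketone, and the bicycle must survive a Lewis acid.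

**15 to 14 to 13.** Two O–Si bonds are cut in turn. This reduces the diene to a β-keto ester and costs no skeletal bond. The demand is that the second silylation follows deprotonation at the CH2 next to the quaternary carbon, not at the already silylated position.

**13 to 9 and 10.** The bond between the ketone carbon and the methylene flanked by both carbonyls is cut, through 12 and 11. This is a two-carbon acylation that also brings in the benzyl ester. It asks only that the carboxyl of 9, one carbon away from a quaternary centre, can be activated.

**9 to 8 to 6.** After the trivial ester cleavage, the C2–CH3 bond is cut, through 7. This removes the second quaternary stereocentre and leaves a planar C2. The methyl nucleophile must add to a β,β-disubstituted enoate next to a quaternary carbon, on the face away from C6.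

**6 to 4 and 5.** The exocyclic C2=C bond is cut. Two carbons of the side chain are traced to a phosphonate, and the forward olefination must work on a ketone with a quaternary α-carbon.

**4 to 3 to 2 to 1.** The ketone is traced to a carbinol, then C1–C6 and C5–C6 are cut, and finally the carbinol C–H bond. The single carbinol centre, made by catalytic reduction, must direct the methylene to its own face and so fix C1 and C5 before it is oxidised away.

## Other disconnections considered

**Alternative 1:** The cut runs through C2–C3 and C1–C5, so that C1 and C2 come from the C3=C4 double bond of the coumarin 3,4,7-trimethyl-2H-chromen-2-one A1 and C3–C5 from a trimethylenemethane donor such as 2-[(trimethylsilyl)methyl]prop-2-en-1-yl acetate A2.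
- Forward step: a zerovalent palladium source, for example Pd(dba)2 with a chiral phosphoramidite, would generate the palladium–trimethylenemethane zwitterion, which should add across the electron-poor alkene of A1 by conjugate addition and ring closure to give the cis-fused cycloadduct A3.
- In its favour: the arene, the Ar6–C2 bond and the phenol oxygen are present from the start. Both quaternary centres and their cis relationship would be set in one catalytic step, and the lactone carbonyl sits on C1 on the same face as the arene, where C6 must end up.
- Against it here: the acceptor is a tetrasubstituted alkene with no extra activating group, a demanding case for forming two adjacent quaternary carbons. A3 also has one carbon too many (the exocyclic methylene on C4) and no C5–C6 bond. Excising the methylene, reducing the lactone carbon to a CH2 bearing a leaving group, closing the three-membered ring from C5 and deoxygenating C4 next to the new cyclopropane would all have to follow before bromination.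
- Comparison: on structure this alternative is the better one for the two quaternary stereocentres, and it equals the chosen plan in never making the aryl–quaternary bond by coupling. On mechanism the chosen cyclocondensation has secure regiochemistry, whereas the cycloaddition to a 3,4-dialkylcoumarin is less certain. On step economy the short front end is offset by the long sequence after A3, so the totals should be similar.

**Alternative 2:** The cut removes C5–C1 and C5–C6 and opens both rings to the acyclic 1,5-enyne (3R)-3-(2-methoxy-4-methylphenyl)-2,3-dimethylhex-1-en-5-yne A4, in which C1=C6 is an isopropenyl group and C4≡C5 a terminal alkyne.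
- Forward step: a π-acid such as Ph3PAuCl/AgSbF6 (monovalent gold) or PtCl2 (divalent platinum) activates the alkyne, the isopropenyl group adds to the alkyne terminus to give a cyclopropyl metal carbene at C4, and a 1,2-hydride shift from C3 leaves the C3=C4 alkene of the bicyclohexene A5.
- In its favour: it is atom-economical, catalytic, and makes both rings and two stereocentres in one step from a precursor built around one quaternary carbon.
- Against it here: the acyclic quaternary stereocentre of A4 is hard to make as one enantiomer, and it alone must decide whether aryl or methyl ends up syn to C6, a distinction with no obvious strong bias. A5 keeps a vinylcyclopropane alkene that must be saturated without ring hydrogenolysis, and the methyl ether must later be cleaved without acid.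
- Comparison: on step economy this alternative is the better one. On structure it is the equal of the chosen plan in avoiding an aryl–quaternary coupling late in the route. On mechanism it is weaker, because the stereochemical relay from C2 to the cyclopropane is unproven, whereas the chosen route sets C1 and C5 by hydroxyl direction and C2 by attack away from C6.

**Alternative 3:** Only C1–C6 is cut, giving a cyclopentane with a tertiary hydroxyl on C1 and a tributylstannylmethyl group on C5, 2-(2-methoxy-4-methylphenyl)-1,2-dimethyl-5-[(tributylstannyl)methyl]cyclopentan-1-ol A6.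
- Forward step: activation of the alcohol ionises C1, and the C6–Sn bond, γ to the cationic centre, closes onto it in a 1,3-elimination with loss of the tributyltin cation to give the aryl methyl ether A7.
- In its favour: it mirrors the likely biogenesis. The ring fusion can only be cis, so C1 needs no control and the carbinol configuration is irrelevant. The Ar6–C2 bond is in place early.
- Against it here: the C1 cation sits beside a quaternary carbon carrying an electron-rich ortho-alkoxyaryl group, so 1,2-aryl or methyl shift, capture by the ether oxygen and simple proton loss all compete with tin-assisted closure. The stannylmethyl group on C5 must be cis to the arene on C2 with little to enforce it. Stoichiometric organotin is used, and A7 still needs non-acidic O-demethylation and two brominations.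
- Comparison: on structure it equals the chosen plan for C1 and is simpler in forming only one bond in its key step. On mechanism the cation is exposed to several well-precedented escape routes, while the chosen key step creates no cation on the bicycle. On step economy the two are probably close, with this alternative carrying the extra deprotection.

Key step: step 10

Remark on the chemistry: the enol-ether double bonds of 7, 14 and 17 and the transient sp3 centres of 12, 17 and 18 are left undefined because every isomer converges on the same product; 15 is drawn as the (1Z,3Z) isomer expected from kinetic deprotonation.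

## Route

**Step 1**
Reactants: 1 2-methylcyclopent-2-en-1-one
Product: 2 (1R)-2-methylcyclopent-2-en-1-ol
Conditions: (3aS)-1-methyl-3,3-diphenyltetrahydro-1H,3H-pyrrolo[1,2-c][1,3,2]oxazaborole (0.1 equiv), BH3·SMe2 (0.7 equiv), THF, −20 °C, slow addition of 1; MeOH quench
Reagents that add atoms: none
Why: Corey–Bakshi–Shibata reduction; the methyl-bearing vinyl arm acts as the large group, so the (S)-configured catalyst should deliver hydride to the face that gives the (R)-carbinol, and the catalysed 1,2-reduction should outrun hydroboration of the alkene. The alcohol is volatile and is best carried forward as a concentrated solution.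

**Step 2**
Reactants: 2 (1R)-2-methylcyclopent-2-en-1-ol
Product: 3 (1S,2R,5R)-1-methylbicyclo[3.1.0]hexan-2-ol
Conditions: Et2Zn (2.2 equiv), CH2I2 (4.4 equiv), CH2Cl2, 0 °C to rt; aq. NH4Cl
Reagents that add atoms: diiodomethane, ICI
Why: Hydroxyl-directed Simmons–Smith cyclopropanation (Furukawa conditions); the zinc alkoxide delivers the methylene to the alkene face cis to oxygen, so the carbinol centre fixes both C1 and C5.

**Step 3**
Reactants: 3 (1S,2R,5R)-1-methylbicyclo[3.1.0]hexan-2-ol
Product: 4 (1S,5R)-1-methylbicyclo[3.1.0]hexan-2-one
Conditions: Pr4N[RuO4] (5 mol%), N-methylmorpholine N-oxide (1.5 equiv), 4 Å MS, CH2Cl2, rt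
Reagents that add atoms: none
Why: Ley–Griffith oxidation of a secondary alcohol under neutral conditions; the cyclopropane and the quaternary C1 are untouched, and the carbinol centre is removed once it has done its directing work.

**Step 4**
Reactants: 4 (1S,5R)-1-methylbicyclo[3.1.0]hexan-2-one; 5 triethyl phosphonoacetate
Product: 6 ethyl (2E)-2-[(1S,5R)-1-methylbicyclo[3.1.0]hexan-2-ylidene]acetate
Conditions: NaH (1.5 equiv), 5 (1.6 equiv), THF, 0 °C; then 4, reflux
Reagents that add atoms: none
Why: Horner–Wadsworth–Emmons olefination; the small stabilised phosphonate anion should add to the five-ring ketone despite the quaternary α-carbon, with the ester turned away from C1, and either alkene geometry serves the next step.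

**Step 5**
Reactants: 6 ethyl (2E)-2-[(1S,5R)-1-methylbicyclo[3.1.0]hexan-2-ylidene]acetate
Product: 8 ethyl 2-[(1S,2S,5R)-1,2-dimethylbicyclo[3.1.0]hexan-2-yl]acetate, via silyl ketene acetal 7 (not isolated)
Conditions: Me2CuLi (2 equiv, from MeLi and CuI), Me3SiCl (4 equiv), THF, −78 to 0 °C; aq. NH4Cl/NH3
Reagents that add atoms: methyllithium (delivered as lithium dimethylcuprate), C[Li]
Why: Silyl chloride-accelerated conjugate addition of a lithium dialkylcuprate; trapping of the adduct as 7 drives addition at the β,β-disubstituted carbon. Methyl should enter C2 on the face opposite C6, because the endo hydrogen of the cyclopropane methylene projects over the five-membered ring while the bridgehead methyl lies near the ring plane; this sets C2 with the acetate arm cis to C6.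

**Step 6**
Reactants: 8 ethyl 2-[(1S,2S,5R)-1,2-dimethylbicyclo[3.1.0]hexan-2-yl]acetate
Product: 9 2-[(1S,2S,5R)-1,2-dimethylbicyclo[3.1.0]hexan-2-yl]acetic acid
Conditions: LiOH·H2O (5 equiv), THF/MeOH/H2O, 50 °C; 1 M HCl to pH 2
Reagents that add atoms: lithium hydroxide, [Li+].[OH-]
Why: Saponification of an ester whose carbonyl is one carbon removed from the quaternary centre; there is no epimerisable centre and the alkyl cyclopropane tolerates brief contact with dilute acid.

**Step 7**
Reactants: 9 2-[(1S,2S,5R)-1,2-dimethylbicyclo[3.1.0]hexan-2-yl]acetic acid; 10 3-(benzyloxy)-3-oxopropanoic acid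
Product: 13 benzyl 4-[(1S,2S,5R)-1,2-dimethylbicyclo[3.1.0]hexan-2-yl]-3-oxobutanoate, via acyl imidazolide 11 (not isolated), via acylmalonic half ester 12 (not isolated)
Conditions: 1,1′-carbonyldiimidazole (1.2 equiv), THF, rt; then 10 (1.5 equiv), MgCl2 (1.5 equiv), Et3N (3 equiv), MeCN, rt to 45 °C; 1 M HCl
Reagents that add atoms: none
Why: Masamune–Brooks homologation; the magnesium enolate of the malonic half ester is C-acylated by 11 and the adduct 12 loses carbon dioxide, which supplies the future Ar1 and Ar2 carbons and the benzyl ester.

**Step 8**
Reactants: 13 benzyl 4-[(1S,2S,5R)-1,2-dimethylbicyclo[3.1.0]hexan-2-yl]-3-oxobutanoate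
Product: 14 benzyl 4-[(1S,2S,5R)-1,2-dimethylbicyclo[3.1.0]hexan-2-yl]-3-[(trimethylsilyl)oxy]but-2-enoate
Conditions: Me3SiCl (1.5 equiv), Et3N (1.6 equiv), toluene, rt; filtration under argon
Reagents that add atoms: chlorotrimethylsilane, C[Si](C)(C)Cl
Why: O-silylation of the enolised β-keto ester with an amine base; it masks the acidic central position so that the next base acts at the CH2 next to the bicycle.

**Step 9**
Reactants: 14 benzyl 4-[(1S,2S,5R)-1,2-dimethylbicyclo[3.1.0]hexan-2-yl]-3-[(trimethylsilyl)oxy]but-2-enoate
Product: 15 (1Z,3Z)-1-(benzyloxy)-4-[(1S,2S,5R)-1,2-dimethylbicyclo[3.1.0]hexan-2-yl]-1,3-bis[(trimethylsilyl)oxy]buta-1,3-diene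
Conditions: LiN(iPr)2 (1.5 equiv), THF, −78 °C; Me3SiCl (1.6 equiv), −78 to 20 °C; pentane, filtration under argon, no aqueous work-up
Reagents that add atoms: chlorotrimethylsilane, C[Si](C)(C)Cl
Why: γ-Deprotonation of the vinylogous ester and O-silylation of the resulting dienolate, the standard second stage of 1,3-bis(silyl enol ether) formation; the diene is moisture-sensitive and is used crude.

**Step 10**
Reactants: 15 (1Z,3Z)-1-(benzyloxy)-4-[(1S,2S,5R)-1,2-dimethylbicyclo[3.1.0]hexan-2-yl]-1,3-bis[(trimethylsilyl)oxy]buta-1,3-diene; 16 4,4-dimethoxybutan-2-one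
Product: 19 benzyl 3-[(1S,2R,5R)-1,2-dimethylbicyclo[3.1.0]hexan-2-yl]-2-hydroxy-6-methylbenzoate, via open-chain enol silyl ether 17 (not isolated), via cyclic aldol 18 (not isolated)
Conditions: 16 (1.3 equiv), TiCl4 (1.3 equiv), CH2Cl2, 4 Å MS, −78 to 0 °C; sat. aq. NaHCO3
Reagents that add atoms: none
Why: TiCl4 ionises the dimethyl acetal of 16 faster than it activates the ketone, and the oxocarbenium ion is attacked by the terminal carbon of 15, the most nucleophilic site of this vinylogous silyl ketene acetal (Mukaiyama-type addition), which forms Ar5–Ar6 and leaves the enol silyl ether 17. The central carbon of 17 then adds to the titanium-bound ketone in a 6-(enolendo)-exo-trig aldol closure that forms Ar2–Ar3 and the only new ring (18). Loss of methanol from the β-alkoxy ketone and of water from the β-hydroxy carbonyl unit, followed by enolisation, aromatises the ring to the salicylate 19. The closest known reaction type is the Lewis acid-mediated formal (3+3) cyclocondensation of 1,3-bis(silyl enol ethers) with β-keto acetals to 6-alkylsalicylates. No surviving stereocentre is created, since the sp3 centres of 17 and 18 are erased on aromatisation, and C1, C2 and C5 have no enolisable or ionisable neighbour here. The selectivity needed is regiochemical, with the methyl on Ar3 beside the ester-bearing Ar2; it rests on the reactivity gap between acetal and ketone in 16 and between terminal and central carbon in 15, and the reverse pairing would also force the tertiary alkyl group between hydroxyl and methyl. Low temperature, close to one equivalent of Lewis acid and a bicarbonate quench limit the contact of the cyclopropane and the new phenol with acid, and the benzyl ester should be inert to TiCl4 at these temperatures.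

**Step 11**
Reactants: 19 benzyl 3-[(1S,2R,5R)-1,2-dimethylbicyclo[3.1.0]hexan-2-yl]-2-hydroxy-6-methylbenzoate
Product: 20 3-[(1S,2R,5R)-1,2-dimethylbicyclo[3.1.0]hexan-2-yl]-2-hydroxy-6-methylbenzoic acid
Conditions: H2 (1 atm), Pd/C (10 wt% Pd, 5 mol%), EtOAc, rt; filtration, evaporation
Reagents that add atoms: none
Why: Hydrogenolysis of the benzylic C–O bond is indifferent to the two ortho groups that shield the carbonyl and needs no acid or base; the unactivated cyclopropane should not be cleaved at ambient pressure, and no bromine is yet present.

**Step 12**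
Reactants: 20 3-[(1S,2R,5R)-1,2-dimethylbicyclo[3.1.0]hexan-2-yl]-2-hydroxy-6-methylbenzoic acid
Product: 22 2,4-dibromo-6-[(1S,2R,5R)-1,2-dimethylbicyclo[3.1.0]hexan-2-yl]-3-methylphenol, via para-bromo acid 21 (not isolated)
Conditions: Br2 (2.05 equiv), NaHCO3 (5 equiv), CH2Cl2/H2O, 0 °C to rt; aq. Na2S2O3
Reagents that add atoms: bromine, BrBr
Why: Electrophilic bromination para to the hydroxyl (Ar4) gives 21, and ipso attack at the carboxylate-bearing ortho carbon (Ar2) followed by loss of carbon dioxide from the σ-adduct completes a bromodecarboxylation of a hydroxybenzoic acid. Bicarbonate keeps the acid as its carboxylate and removes hydrogen bromide, which protects the cyclopropane, and thiosulfate should return any over-brominated dienone to the phenol.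

## Compound list

1 | 2-methylcyclopent-2-en-1-one | CC1=CCCC1=O | starting material
2 | (1R)-2-methylcyclopent-2-en-1-ol | O[C@@H]1CCC=C1C | intermediate
3 | (1S,2R,5R)-1-methylbicyclo[3.1.0]hexan-2-ol (hydroxyl cis to the cyclopropane) | O[C@@H]1CC[C@@H]2C[C@@]21C | intermediate
4 | (1S,5R)-1-methylbicyclo[3.1.0]hexan-2-one | O=C1CC[C@@H]2C[C@@]21C | intermediate
5 | triethyl phosphonoacetate | CCOC(=O)CP(=O)(OCC)OCC | starting material
6 | ethyl (2E)-2-[(1S,5R)-1-methylbicyclo[3.1.0]hexan-2-ylidene]acetate | CCOC(=O)/C=C1\CC[C@@H]2C[C@@]21C | intermediate
7 | {2-[(1S,2S,5R)-1,2-dimethylbicyclo[3.1.0]hexan-2-yl]-1-ethoxyethenyl}oxy(trimethyl)silane (silyl ketene acetal, not isolated) | CCOC(O[Si](C)(C)C)=C[C@]1(C)CC[C@@H]2C[C@@]21C | intermediate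
8 | ethyl 2-[(1S,2S,5R)-1,2-dimethylbicyclo[3.1.0]hexan-2-yl]acetate | CCOC(=O)C[C@]1(C)CC[C@@H]2C[C@@]21C | intermediate
9 | 2-[(1S,2S,5R)-1,2-dimethylbicyclo[3.1.0]hexan-2-yl]acetic acid | OC(=O)C[C@]1(C)CC[C@@H]2C[C@@]21C | intermediate
10 | 3-(benzyloxy)-3-oxopropanoic acid (monobenzyl malonate) | OC(=O)CC(=O)OCc1ccccc1 | starting material
11 | 2-[(1S,2S,5R)-1,2-dimethylbicyclo[3.1.0]hexan-2-yl]-1-(1H-imidazol-1-yl)ethan-1-one (acyl imidazolide, not isolated) | O=C(C[C@]1(C)CC[C@@H]2C[C@@]21C)n1ccnc1 | intermediate
12 | 2-[(benzyloxy)carbonyl]-4-[(1S,2S,5R)-1,2-dimethylbicyclo[3.1.0]hexan-2-yl]-3-oxobutanoic acid (acylmalonic half ester, not isolated) | OC(=O)C(C(=O)OCc1ccccc1)C(=O)C[C@]1(C)CC[C@@H]2C[C@@]21C | intermediate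
13 | benzyl 4-[(1S,2S,5R)-1,2-dimethylbicyclo[3.1.0]hexan-2-yl]-3-oxobutanoate | O=C(CC(=O)C[C@]1(C)CC[C@@H]2C[C@@]21C)OCc1ccccc1 | intermediate
14 | benzyl 4-[(1S,2S,5R)-1,2-dimethylbicyclo[3.1.0]hexan-2-yl]-3-[(trimethylsilyl)oxy]but-2-enoate (alkene geometry undefined) | C[Si](C)(C)OC(C[C@]1(C)CC[C@@H]2C[C@@]21C)=CC(=O)OCc1ccccc1 | intermediate
15 | (1Z,3Z)-1-(benzyloxy)-4-[(1S,2S,5R)-1,2-dimethylbicyclo[3.1.0]hexan-2-yl]-1,3-bis[(trimethylsilyl)oxy]buta-1,3-diene | c1ccccc1CO/C(O[Si](C)(C)C)=C/C(O[Si](C)(C)C)=C/[C@]1(C)CC[C@@H]2C[C@@]21C | intermediate
16 | 4,4-dimethoxybutan-2-one | CC(=O)CC(OC)OC | starting material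
17 | benzyl 4-[(1S,2S,5R)-1,2-dimethylbicyclo[3.1.0]hexan-2-yl]-5-methoxy-7-oxo-3-[(trimethylsilyl)oxy]oct-2-enoate (not isolated; C4, C5 and alkene undefined) | O=C(OCc1ccccc1)C=C(O[Si](C)(C)C)C(C(CC(C)=O)OC)[C@]1(C)CC[C@@H]2C[C@@]21C | intermediate
18 | benzyl 3-[(1S,2S,5R)-1,2-dimethylbicyclo[3.1.0]hexan-2-yl]-6-hydroxy-4-methoxy-6-methyl-2-oxocyclohexane-1-carboxylate (not isolated; ring centres undefined) | O=C(OCc1ccccc1)C1C(=O)C([C@]2(C)CC[C@@H]3C[C@@]32C)C(OC)CC1(C)O | intermediate
19 | benzyl 3-[(1S,2R,5R)-1,2-dimethylbicyclo[3.1.0]hexan-2-yl]-2-hydroxy-6-methylbenzoate | Cc1ccc([C@]2(C)CC[C@@H]3C[C@@]32C)c(O)c1C(=O)OCc1ccccc1 | intermediate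
20 | 3-[(1S,2R,5R)-1,2-dimethylbicyclo[3.1.0]hexan-2-yl]-2-hydroxy-6-methylbenzoic acid | Cc1ccc([C@]2(C)CC[C@@H]3C[C@@]32C)c(O)c1C(=O)O | intermediate
21 | 5-bromo-3-[(1S,2R,5R)-1,2-dimethylbicyclo[3.1.0]hexan-2-yl]-2-hydroxy-6-methylbenzoic acid (not isolated) | Cc1c(Br)cc([C@]2(C)CC[C@@H]3C[C@@]32C)c(O)c1C(=O)O | intermediate
22 | 2,4-dibromo-6-[(1S,2R,5R)-1,2-dimethylbicyclo[3.1.0]hexan-2-yl]-3-methylphenol | Cc1c(Br)cc([C@]2(C)CC[C@@H]3C[C@@]32C)c(O)c1Br | target

## Step count and least certain steps

Total step count: 12. Longest linear sequence: 12 steps, from 1 to 22.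

**Step 10 (key step).** The most likely failure is slow attack of the diene terminus, which carries a tertiary alkyl group, on the oxocarbenium ion. Lewis-acid desilylation back to 13 could then overtake carbon–carbon bond formation. Prolonged contact with TiCl4 and the hydrogen chloride released on aromatisation could also open the cyclopropane, with capture of C1 by the new phenol oxygen. The fallback makes the same two bonds with anions instead of a Lewis acid and needs no silyl diene. It sets out from 13: the dianion (LiN(iPr)2, 2.2 equiv, THF, −78 °C) reacts at its γ-carbon with purchased (2-methyl-1,3-dioxolan-2-yl)acetaldehyde to form Ar5–Ar6 as an aldol bond, giving benzyl 4-[(1S,2S,5R)-1,2-dimethylbicyclo[3.1.0]hexan-2-yl]-5-hydroxy-6-(2-methyl-1,3-dioxolan-2-yl)-3-oxohexanoate F1. Pyridinium p-toluenesulfonate in wet acetone then frees the methyl ketone benzyl 4-[(1S,2S,5R)-1,2-dimethylbicyclo[3.1.0]hexan-2-yl]-5-hydroxy-3,7-dioxooctanoate F2. Piperidinium acetate closes Ar2–Ar3 by intramolecular Knoevenagel condensation, and two dehydrations bring the sequence back to the route at 19.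

**Step 5.** The most likely failure is insufficient reactivity of the β,β-disubstituted enoate when a second contiguous quaternary carbon must form, so that 6 is recovered or reduced. Loss of facial selectivity, or ring opening through the copper intermediate beside the cyclopropane, are further risks. The fallback changes the acceptor and sets out from 4. Knoevenagel condensation with Meldrum's acid (TiCl4, pyridine, THF) gives 2,2-dimethyl-5-[(1S,5R)-1-methylbicyclo[3.1.0]hexan-2-ylidene]-1,3-dioxane-4,6-dione F3. MeMgBr with catalytic CuBr·SMe2 should add to this far more electrophilic alkene on the same face to give 5-[(1S,2S,5R)-1,2-dimethylbicyclo[3.1.0]hexan-2-yl]-2,2-dimethyl-1,3-dioxane-4,6-dione F4. Heating in wet pyridine hydrolyses and decarboxylates F4 and rejoins the route at 9, in the same number of operations as steps 4 to 6.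

**Step 4.** The most likely failure is enolisation of the ketone at C3 by the phosphonate anion, together with slow addition to a carbonyl that is both hindered and conjugated with the cyclopropane, which gives incomplete conversion of a volatile substrate. The fallback is a Peterson olefination from 4: the lithium enolate of ethyl (trimethylsilyl)acetate (LiN(iPr)2, THF, −78 °C) adds to give the β-silyl alkoxide of ethyl 2-[(1S,5R)-2-hydroxy-1-methylbicyclo[3.1.0]hexan-2-yl]-2-(trimethylsilyl)acetate F5, which eliminates on warming and rejoins the route at 6.

**Step 12.** The most likely failures are incomplete ipso substitution at the crowded Ar2, which stops at 21; over-bromination of the product phenolate to a dienone; and opening of the cyclopropane by hydrogen bromide if the buffer is locally exhausted. The fallback separates the two events and sets out from 20. Protodecarboxylation (Ag2CO3 catalyst, DMSO, 120 °C) gives 2-[(1S,2R,5R)-1,2-dimethylbicyclo[3.1.0]hexan-2-yl]-5-methylphenol F6. Two equivalents of N-bromosuccinimide in MeCN at 0 °C then brominate the only open activated positions, para first to 4-bromo-2-[(1S,2R,5R)-1,2-dimethylbicyclo[3.1.0]hexan-2-yl]-5-methylphenol F7 and then ortho, arriving at 22 without free hydrogen bromide.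

## Further compounds

F1 | step 10 | benzyl 4-[(1S,2S,5R)-1,2-dimethylbicyclo[3.1.0]hexan-2-yl]-5-hydroxy-6-(2-methyl-1,3-dioxolan-2-yl)-3-oxohexanoate | O=C(CC(=O)C(C(O)CC1(C)OCCO1)[C@]1(C)CC[C@@H]2C[C@@]21C)OCc1ccccc1
F2 | step 10 | benzyl 4-[(1S,2S,5R)-1,2-dimethylbicyclo[3.1.0]hexan-2-yl]-5-hydroxy-3,7-dioxooctanoate | O=C(CC(=O)C(C(O)CC(C)=O)[C@]1(C)CC[C@@H]2C[C@@]21C)OCc1ccccc1
F3 | step 5 | 2,2-dimethyl-5-[(1S,5R)-1-methylbicyclo[3.1.0]hexan-2-ylidene]-1,3-dioxane-4,6-dione | CC1(C)OC(=O)C(=C2CC[C@@H]3C[C@@]32C)C(=O)O1
F4 | step 5 | 5-[(1S,2S,5R)-1,2-dimethylbicyclo[3.1.0]hexan-2-yl]-2,2-dimethyl-1,3-dioxane-4,6-dione | CC1(C)OC(=O)C([C@]2(C)CC[C@@H]3C[C@@]32C)C(=O)O1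
F5 | step 4 | ethyl 2-[(1S,5R)-2-hydroxy-1-methylbicyclo[3.1.0]hexan-2-yl]-2-(trimethylsilyl)acetate | CCOC(=O)C([Si](C)(C)C)C1(O)CC[C@@H]2C[C@@]21C
F6 | step 12 | 2-[(1S,2R,5R)-1,2-dimethylbicyclo[3.1.0]hexan-2-yl]-5-methylphenol | Cc1ccc([C@]2(C)CC[C@@H]3C[C@@]32C)c(O)c1
F7 | step 12 | 4-bromo-2-[(1S,2R,5R)-1,2-dimethylbicyclo[3.1.0]hexan-2-yl]-5-methylphenol | Cc1cc(O)c([C@]2(C)CC[C@@H]3C[C@@]32C)cc1Br
A1 | alternative 1 | 3,4,7-trimethyl-2H-chromen-2-one | Cc1ccc2c(c1)OC(=O)C(C)=C2C
A2 | alternative 1 | 2-[(trimethylsilyl)methyl]prop-2-en-1-yl acetate | CC(=O)OCC(=C)C[Si](C)(C)C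
A3 | alternative 1 | cis-3a,7,9b-trimethyl-2-methylidene-1,2,3,9b-tetrahydrocyclopenta[c]chromen-4(3aH)-one | Cc1ccc2c(c1)OC(=O)[C@@]1(C)CC(=C)C[C@@]21C
A4 | alternative 2 | (3R)-3-(2-methoxy-4-methylphenyl)-2,3-dimethylhex-1-en-5-yne | COc1cc(C)ccc1[C@](C(C)=C)(C)CC#C
A5 | alternative 2 | 4-(2-methoxy-4-methylphenyl)-4,5-dimethylbicyclo[3.1.0]hex-2-ene (aryl cis to the cyclopropane methylene) | COc1cc(C)ccc1[C@]2(C)C=C[C@@H]3C[C@@]32C
A6 | alternative 3 | 2-(2-methoxy-4-methylphenyl)-1,2-dimethyl-5-[(tributylstannyl)methyl]cyclopentan-1-ol (aryl and stannylmethyl cis; carbinol centre undefined) | COc1cc(C)ccc1[C@]2(C)CC[C@H](C[Sn](CCCC)(CCCC)CCCC)C2(C)O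
A7 | alternative 3 | 2-[(1S,2R,5R)-1,2-dimethylbicyclo[3.1.0]hexan-2-yl]-1-methoxy-4-methylbenzene | COc1cc(C)ccc1[C@]2(C)CC[C@@H]3C[C@@]32C
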